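**Retrosynthetic overview**
- Side chain first, the only step outside the ring: the α′-enolate of enaminone 1 is alkylated with 1-bromodocosane 2 to give the C26 enaminone 3. C22 plus the methyl of 1 makes the C23 chain, and 3 already holds C3, C4 and C5 of the pyrrole.
- Key disconnection N1–C5 (C–N): vinylogous transamidation of 3 with glycine methyl ester hydrochloride 4 gives the secondary enaminone 5. This bond joins the two halves and brings in N1, C2 and the ester.
- Ring formation (one ring, the pyrrole, formed last): 5 closes in the same flask at C2–C3 through the O-silyl azadiene 6 and aromatises by loss of silanol to target 7.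
- Order: chain, then C–N union, then pyrrole closure. No protecting groups and no redox steps.

Assumption: the chain in the SMILES is read as unbranched C23H47 (target C29H53NO2). The molecule has no stereocentre, so there is no enantiomer to select, and only the C=C/C=N geometries of 1, 3, 5 and 6 are specified.

**Step 1**
Reactants: 1 (E)-4-(dimethylamino)but-3-en-2-one; 2 1-bromodocosane
Product: 3 (E)-1-(dimethylamino)hexacos-1-en-3-one
Conditions: LDA (1.3 equiv, commercial solution), 1 (1.3 equiv), THF, −78 °C, 1 h; 2 (1.0 equiv) in THF–DMPU 4:1, −78 °C → rt, 16 h
Reagents that add atoms: none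
Why: Kinetic deprotonation of the vinylogous amide at its only acidic sp3 site (the α′-methyl, the same enolate that is silylated to make 1-amino-3-siloxydienes) gives an electron-rich, amide-like lithium enolate that C-alkylates the primary bromide by SN2 (enolate alkylation), with the bromide as limiting reagent and excess 1 washed out with water; no stereocentre is formed and the E-enaminone geometry is kept.

**Step 2**
Reactants: 3 (E)-1-(dimethylamino)hexacos-1-en-3-one; 4 glycine methyl ester hydrochloride
Product: 7 methyl 3-tricosyl-1H-pyrrole-2-carboxylate, via secondary enaminone 5 (not isolated), via O-silyl azadiene 6 (not isolated)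
Conditions: 4 (1.1 equiv), NaOAc (1.1 equiv), THF–MeOH 4:1, 50 °C, 3 h; evaporate, PhMe chase; Et3N (5 equiv), TMSOTf (3 equiv), CH2Cl2, 0 → 40 °C, 6 h; aq NaHCO3
Reagents that add atoms: trimethylsilyl trifluoromethanesulfonate (TMSOTf), C[Si](C)(C)OS(=O)(=O)C(F)(F)F (its Me3Si group is carried by 6 only; no reagent atom remains in 7)
Why: Proposed new method: buffered vinylogous transamidation (addition–elimination at C1 of 3, volatile Me2NH leaving) first makes the key N1–C5 bond and gives the H-bonded Z-enaminone 5, whose CH2 is held away from a deactivated vinylogous-amide C=O; TMSOTf/Et3N is then proposed to O-silylate 5 to azadiene 6 (H-bond broken, C4–C5 free to rotate, and C4 no longer nucleophilic, so the competing Dieckmann closure to a 3-hydroxypyrrole is shut off), to N-activate 6 as an iminium ion whose glycine CH2 is soft-enolised by Et3N to a conjugated azomethine ylide, and to let this 6π 1,5-dipole electrocyclise (equally, a 5-exo-trig Mukaiyama-type aldol on the silyloxocarbenium form) to form C2–C3, after which nitrogen-assisted loss of Me3SiOH aromatises irreversibly to 7; the closest known reaction types are the alkoxide-mediated intramolecular Knoevenagel cyclisation of N-(3-oxoalkenyl)glycinates, the pyrrole synthesis from 3-chloropropeniminium salts and glycinates, the 1,5-electrocyclisation of 2-azapentadienyl anions, and amine/silyl triflate soft-enolisation aldol reactions; no stereocentre survives.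

**Compound list**
1 | (E)-4-(dimethylamino)but-3-en-2-one | CC(=O)/C=C/N(C)C | starting material
2 | 1-bromodocosane | CCCCCCCCCCCCCCCCCCCCCCBr | starting material
3 | (E)-1-(dimethylamino)hexacos-1-en-3-one | CCCCCCCCCCCCCCCCCCCCCCCC(=O)/C=C/N(C)C | intermediate
4 | glycine methyl ester hydrochloride | COC(=O)CN.Cl | starting material
5 | methyl N-[(1Z)-3-oxohexacos-1-en-1-yl]glycinate | CCCCCCCCCCCCCCCCCCCCCCCC(=O)/C=C\NCC(=O)OC | intermediate
6 | methyl N-[(1E,2Z)-3-(trimethylsilyloxy)hexacos-2-en-1-ylidene]glycinate | CCCCCCCCCCCCCCCCCCCCCCC/C(O[Si](C)(C)C)=C/C=N/CC(=O)OC | intermediate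
7 | methyl 3-tricosyl-1H-pyrrole-2-carboxylate | CCCCCCCCCCCCCCCCCCCCCCCc1cc[nH]c1C(=O)OC | target

**Total step count:** 2. **Longest linear sequence:** 2.

**Steps most likely to fail**
The route has only two steps, so the two stages of step 2 are ranked separately.

1. Step 2, ring-closure stage (the proposed new step). Silylation may stall at 6, drain into an α′-silyl dienol ether, or C-silylate the glycinate. The fallback uses known chemistry and sets out from 3. Heating 3 with commercial dimethyl aminomalonate hydrochloride and NaOAc in refluxing acetic acid (aminomalonate pyrrole condensation of the Kleinspehn type) gives, by amine exchange, dimethyl 2-{[(1Z)-3-oxohexacos-1-en-1-yl]amino}propanedioate F1. Its doubly activated CH closes onto the ketone under acid catalysis. The resulting 2,2-diester aromatises by dealkoxycarbonylation, and the fallback comes back to the route at 7.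

2. Step 1. The waxy bromide may react slowly, and proton transfer may lead to dialkylation. The fallback sets out from 2. The dianion of methyl acetoacetate (NaH, then n-BuLi, THF, 0 °C) is γ-alkylated with 2 to give methyl 3-oxohexacosanoate F2. Saponification with aqueous NaOH in THF–MeOH, then acidification and warming, decarboxylates it to pentacosan-2-one F3. Condensation of F3 with DMF dimethyl acetal (PhMe, 110 °C) takes place at the methyl group, and the fallback comes back to the route at 3.

3. Step 2, C–N exchange stage. The glycine ester may self-condense to the diketopiperazine, or the exchange may stay incomplete. The fallback sets out from 3. Hydrolysis with 2 M NaOH in THF–EtOH at 60 °C and careful acidification with AcOH gives (Z)-1-hydroxyhexacos-1-en-3-one F4, the enol of the β-keto aldehyde. F4 condenses at room temperature with 4 and NaOAc in THF–MeOH, now with water as the leaving group, and the fallback comes back to the route at 5.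

**Further compounds**
F1 | step 2 | dimethyl 2-{[(1Z)-3-oxohexacos-1-en-1-yl]amino}propanedioate | CCCCCCCCCCCCCCCCCCCCCCCC(=O)/C=C\NC(C(=O)OC)C(=O)OC
F2 | step 1 | methyl 3-oxohexacosanoate | CCCCCCCCCCCCCCCCCCCCCCCC(=O)CC(=O)OC
F3 | step 1 | pentacosan-2-one | CCCCCCCCCCCCCCCCCCCCCCCC(C)=O
F4 | step 2 | (Z)-1-hydroxyhexacos-1-en-3-one | CCCCCCCCCCCCCCCCCCCCCCCC(=O)/C=C\O
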